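**Plan**

1. Flavanone numbering is used for every intermediate: ring C is O1, C2, C3, C4; ring A is C4a, C5, C6, C7, C8, C8a; ring B is the chromenyl group on C2 (primed locants); the side chain on C8 is C1''–C3''. In the monocyclic dihydropyranones, pyranone C5 and C6 are therefore called C4a and C8a.
2. Enabling feature: ring A (C4a, C5, C6, C7, C8, C8a) carries oxygen on C5, C7 and C8a, that is on every second carbon as in a cyclised poly-β-carbonyl chain, and the oxygen on C8a is the ether O1 of ring C. Ring A can therefore be closed last, between C4a and C5, from a masked acylketene chain hanging on C8a of a finished dihydropyranone.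
3. Retrosynthetic cuts: C4a–C5 (ring A; C5–C7 return to a 1,3-dioxin-4-one), then C8–C8a (dioxinone dienol ether plus a C8a-unsubstituted dihydropyranone), then O1–C8a and C2–C3 (hetero-Diels–Alder on the ring B aldehyde), C8–C1'' (γ-alkylation of the dioxinone) and C2–C1' (formylation).
4. Forward order: ring B chromene aldehyde, then ring C by catalytic asymmetric hetero-Diels–Alder, then side chain and dioxinone joined at C8a by Lewis-acid conjugate addition and re-oxidation (no base meets the C2/C3 unit), then ring A by thermolysis, then desilylation.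
5. Stereochemistry: the only stereocentre, C2 (S), comes from catalyst-controlled Si-face addition in the hetero-Diels–Alder step; afterwards it meets only catalytic Lewis acid, neutral heat and buffered fluoride. All other stereocentres of intermediates are transient.

Key step: step 11

Remark: the (S,S)-salen chromium chloride complex is assumed to be the antipode that leaves the Si face of aldehyde 8 open, as with simple aryl aldehydes; if the sense is the opposite, the mirror-image complex is used.

**Route**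

Step 1
Reactants: 1 4-bromobenzene-1,3-diol; 2 3-methylbut-2-enoic acid
Product: 3 6-bromo-7-hydroxy-2,2-dimethyl-2,3-dihydro-4H-chromen-4-one
Conditions: P2O5, MeSO3H, 70 °C
Reagents that add atoms: none
Why: Friedel–Crafts acylation by the activated acid occurs at C6 of the resorcinol (para to one hydroxyl, ortho to the other; C4 carries bromine and C2 is flanked twice), and the aryl enone closes by oxa-Michael addition of the ortho hydroxyl, the usual one-pot route from resorcinols to 2,2-dimethylchroman-4-ones.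

Step 2
Reactants: 3 6-bromo-7-hydroxy-2,2-dimethyl-2,3-dihydro-4H-chromen-4-one
Product: 4 6-bromo-7-(tert-butyldimethylsilyloxy)-2,2-dimethyl-2,3-dihydro-4H-chromen-4-one
Conditions: TBSCl, imidazole, DMF, rt
Reagents that add atoms: tert-butyldimethylsilyl chloride, CC(C)(C)[Si](C)(C)Cl
Why: Imidazole-promoted silylation of the single phenol protects O7 against the hydride, the organolithium and the Lewis acids used later, and the group leaves with fluoride at the end.

Step 3
Reactants: 4 6-bromo-7-(tert-butyldimethylsilyloxy)-2,2-dimethyl-2,3-dihydro-4H-chromen-4-one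
Product: 6 6-bromo-7-(tert-butyldimethylsilyloxy)-2,2-dimethyl-2H-chromene, via chromanol 5 (not isolated)
Conditions: NaBH4, THF/EtOH, 0 °C; then p-TsOH·H2O (cat.), toluene, 60 °C
Reagents that add atoms: none
Why: Borohydride reduces the aryl ketone to benzylic alcohol 5, which loses water by acid-catalysed E1 dehydration through a cation stabilised by the ortho ring oxygen and the para silyloxy group, the standard chromanone-to-chromene sequence.

Step 4
Reactants: 6 6-bromo-7-(tert-butyldimethylsilyloxy)-2,2-dimethyl-2H-chromene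
Product: 8 7-(tert-butyldimethylsilyloxy)-2,2-dimethyl-2H-chromene-6-carbaldehyde, via aryllithium 7 (not isolated)
Conditions: n-BuLi, THF, −78 °C; DMF, −78 to −40 °C; aq. NH4Cl
Reagents that add atoms: N,N-dimethylformamide, CN(C)C=O
Why: Bromine–lithium exchange at −78 °C gives aryllithium 7, which DMF formylates (Bouveault-type formylation), the low temperature holding back 1,3-migration of silicon from oxygen to the lithiated carbon.

Step 5
Reactants: 8 7-(tert-butyldimethylsilyloxy)-2,2-dimethyl-2H-chromene-6-carbaldehyde; 9 (E)-1-methoxy-3-(trimethylsilyloxy)buta-1,3-diene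
Product: 11 (2S)-2-[7-(tert-butyldimethylsilyloxy)-2,2-dimethyl-2H-chromen-6-yl]-2,3-dihydro-4H-pyran-4-one, via cycloadduct 10 (not isolated)
Conditions: (S,S)-N,N'-bis(3,5-di-tert-butylsalicylidene)-1,2-cyclohexanediaminochromium chloride (5 mol %), 4 Å molecular sieves, t-BuOMe, −20 °C to rt; then CF3CO2H (cat.), CH2Cl2, 0 °C
Reagents that add atoms: none
Why: Catalytic asymmetric hetero-Diels–Alder reaction in which the chiral chromium Lewis acid binds the aldehyde and leaves its Si face open to the electron-rich diene, which fixes C2 as S, after which acid converts cycloadduct 10 into the enone by loss of methanol and of the silyl group.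

Step 6
Reactants: 12 3-methylbutane-1,3-diol
Product: 13 4-iodo-2-methylbutan-2-ol
Conditions: I2, PPh3, imidazole, CH2Cl2, 0 °C to rt
Reagents that add atoms: iodine, II
Why: Appel-type iodination, in which iodide displaces the oxyphosphonium ion of the primary alcohol in an SN2 step that the tertiary alcohol cannot undergo.

Step 7
Reactants: 13 4-iodo-2-methylbutan-2-ol
Product: 14 triethyl[(4-iodo-2-methylbutan-2-yl)oxy]silane
Conditions: TESOTf, 2,6-lutidine, CH2Cl2, −78 to 0 °C
Reagents that add atoms: triethylsilyl trifluoromethanesulfonate, CC[Si](CC)(CC)OS(=O)(=O)C(F)(F)F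
Why: A silyl triflate with a hindered pyridine base silylates the tertiary alcohol under conditions to which the primary iodide is inert.

Step 8
Reactants: 15 2,2,6-trimethyl-4H-1,3-dioxin-4-one; 14 triethyl[(4-iodo-2-methylbutan-2-yl)oxy]silane
Product: 17 2,2-dimethyl-6-[4-methyl-4-(triethylsilyloxy)pentyl]-4H-1,3-dioxin-4-one, via lithium dienolate 16 (not isolated)
Conditions: LiN(iPr)2, THF, −78 °C; then 14, DMPU, −78 to −20 °C
Reagents that add atoms: none
Why: Vinylogous enolate alkylation, in which deprotonation of the C6 methyl group gives cross-conjugated dienolate 16 and this reacts with the primary iodide at its γ-carbon once DMPU has loosened the lithium aggregates, forming C8–C1''.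

Step 9
Reactants: 17 2,2-dimethyl-6-[4-methyl-4-(triethylsilyloxy)pentyl]-4H-1,3-dioxin-4-one
Product: 19 2,2-dimethyl-6-[4-methyl-4-(triethylsilyloxy)pentylidene]-4-(trimethylsilyloxy)-1,3-diox-4-ene (E/Z mixture), via lithium dienolate 18 (not isolated)
Conditions: LiN(iPr)2, THF, −78 °C; then TMSCl, −78 °C to rt
Reagents that add atoms: chlorotrimethylsilane, C[Si](C)(C)Cl
Why: A second γ-deprotonation followed by O-silylation gives the silyl dienol ether that serves as the carbon nucleophile in vinylogous Mukaiyama reactions.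

Step 10
Reactants: 11 (2S)-2-[7-(tert-butyldimethylsilyloxy)-2,2-dimethyl-2H-chromen-6-yl]-2,3-dihydro-4H-pyran-4-one; 19 2,2-dimethyl-6-[4-methyl-4-(triethylsilyloxy)pentylidene]-4-(trimethylsilyloxy)-1,3-diox-4-ene
Product: 21 (2S)-2-[7-(tert-butyldimethylsilyloxy)-2,2-dimethyl-2H-chromen-6-yl]-6-[1-(2,2-dimethyl-4-oxo-4H-1,3-dioxin-6-yl)-4-methyl-4-(triethylsilyloxy)pentyl]-2,3-dihydro-4H-pyran-4-one (both epimers at the side-chain CH), via silyl enol ether 20 (not isolated)
Conditions: 19 (1.5 equiv), TMSOTf (0.2 equiv), 2,6-di-tert-butyl-4-methylpyridine, CH2Cl2, −78 °C; then Pd(OAc)2 (1.1 equiv), MeCN, rt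
Reagents that add atoms: none
Why: Vinylogous Mukaiyama–Michael addition followed by Saegusa–Ito oxidation: the silyl triflate turns the enone into a 4-silyloxy oxocarbenium ion that the dienol ether attacks at C8a through its γ-carbon, silyl transfer leaves the enol ether regiospecifically at C4=C4a, and Pd(OAc)2 restores the C4a=C8a double bond by β-hydride elimination of the only available hydrogen, so that the two new stereocentres (C8a, removed here, and the side-chain CH, removed in step 11) need no control.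

Step 11
Reactants: 21 (2S)-2-[7-(tert-butyldimethylsilyloxy)-2,2-dimethyl-2H-chromen-6-yl]-6-[1-(2,2-dimethyl-4-oxo-4H-1,3-dioxin-6-yl)-4-methyl-4-(triethylsilyloxy)pentyl]-2,3-dihydro-4H-pyran-4-one
Product: 24 (2S)-2-[7-(tert-butyldimethylsilyloxy)-2,2-dimethyl-2H-chromen-6-yl]-5,7-dihydroxy-8-[3-methyl-3-(triethylsilyloxy)butyl]-2,3-dihydro-4H-chromen-4-one, via acylketene 22 (not isolated), via cyclohexadienone tautomer 23 (not isolated)
Conditions: toluene (0.005 M), 4 Å molecular sieves, argon, 110 °C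
Reagents that add atoms: none
Why: Proposed new method: retro-[4+2] loss of acetone from the dioxinone near 110 °C gives acylketene 22 (C5 is the ketene carbon), whose C7 ketone enolises toward the doubly activated C8–H so that C5=C6, C7=C8 and C8a=C4a make up a ketene-terminated triene. Ring A then closes between C4a and C5 by thermal disrotatory 6π-electrocyclisation (six-membered, endo mode; in polar terms, C-acylation of the nucleophilic α-carbon of the vinylogous ester followed by loss of the C8 proton), and cyclohexadienone 23 tautomerises to the 5,7-dihydroxyarene. The closest known reactions are the thermolysis of dioxinones to acylketenes with biomimetic aromatisation to resorcylates and the benzannulation of dienylketenes by 6π-electrocyclisation; neither has been run on a dihydropyranone. No stereocentre is created: C4a and the side-chain carbon become sp2 and C2 is not touched under neutral conditions. The step needs attack of C4a on the ketene to outrun dimerisation and O-acylation; this is secured by high dilution, by the absence of any free hydroxyl (O1 is a ring ether, O2' and the chain oxygen are silylated) and by the fact that only C4a reaches C5 through a six-membered transition state, so that the chain is fixed next to O1 by construction.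

Step 12
Reactants: 24 (2S)-2-[7-(tert-butyldimethylsilyloxy)-2,2-dimethyl-2H-chromen-6-yl]-5,7-dihydroxy-8-[3-methyl-3-(triethylsilyloxy)butyl]-2,3-dihydro-4H-chromen-4-one
Product: 25 (2S)-5,7-dihydroxy-8-(3-hydroxy-3-methylbutyl)-2-(7-hydroxy-2,2-dimethyl-2H-chromen-6-yl)-2,3-dihydro-4H-chromen-4-one
Conditions: HF·pyridine, pyridine, THF, 0 °C to rt
Reagents that add atoms: none
Why: Fluoride-mediated desilylation removes the aryl silyl ether and the tertiary triethylsilyl ether, and the pyridine buffer keeps the medium free of the phenoxide that would open ring C and racemise C2.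

**Compound list**

1 | 4-bromobenzene-1,3-diol | Oc1ccc(Br)c(O)c1 | starting material
2 | 3-methylbut-2-enoic acid | CC(C)=CC(=O)O | starting material
3 | 6-bromo-7-hydroxy-2,2-dimethyl-2,3-dihydro-4H-chromen-4-one | CC1(C)CC(=O)c2cc(Br)c(O)cc2O1 | intermediate
4 | 6-bromo-7-(tert-butyldimethylsilyloxy)-2,2-dimethyl-2,3-dihydro-4H-chromen-4-one | CC1(C)CC(=O)c2cc(Br)c(O[Si](C)(C)C(C)(C)C)cc2O1 | intermediate
5 | 6-bromo-7-(tert-butyldimethylsilyloxy)-2,2-dimethylchroman-4-ol, racemic (not isolated) | CC1(C)CC(O)c2cc(Br)c(O[Si](C)(C)C(C)(C)C)cc2O1 | intermediate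
6 | 6-bromo-7-(tert-butyldimethylsilyloxy)-2,2-dimethyl-2H-chromene | CC1(C)C=Cc2cc(Br)c(O[Si](C)(C)C(C)(C)C)cc2O1 | intermediate
7 | [7-(tert-butyldimethylsilyloxy)-2,2-dimethyl-2H-chromen-6-yl]lithium (not isolated) | [Li]c1cc2C=CC(C)(C)Oc2cc1O[Si](C)(C)C(C)(C)C | intermediate
8 | 7-(tert-butyldimethylsilyloxy)-2,2-dimethyl-2H-chromene-6-carbaldehyde | O=Cc1cc2C=CC(C)(C)Oc2cc1O[Si](C)(C)C(C)(C)C | intermediate
9 | (E)-1-methoxy-3-(trimethylsilyloxy)buta-1,3-diene | CO/C=C/C(=C)O[Si](C)(C)C | starting material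
10 | (2S)-2-[7-(tert-butyldimethylsilyloxy)-2,2-dimethyl-2H-chromen-6-yl]-6-methoxy-4-(trimethylsilyloxy)-3,6-dihydro-2H-pyran, acetal carbon undefined (not isolated) | COC1C=C(O[Si](C)(C)C)C[C@@H](c2cc3C=CC(C)(C)Oc3cc2O[Si](C)(C)C(C)(C)C)O1 | intermediate
11 | (2S)-2-[7-(tert-butyldimethylsilyloxy)-2,2-dimethyl-2H-chromen-6-yl]-2,3-dihydro-4H-pyran-4-one | O=C1C=CO[C@H](c2cc3C=CC(C)(C)Oc3cc2O[Si](C)(C)C(C)(C)C)C1 | intermediate
12 | 3-methylbutane-1,3-diol | CC(C)(O)CCO | starting material
13 | 4-iodo-2-methylbutan-2-ol | CC(C)(O)CCI | intermediate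
14 | triethyl[(4-iodo-2-methylbutan-2-yl)oxy]silane | CC[Si](CC)(CC)OC(C)(C)CCI | intermediate
15 | 2,2,6-trimethyl-4H-1,3-dioxin-4-one | CC1=CC(=O)OC(C)(C)O1 | starting material
16 | lithium 2,2-dimethyl-6-methylidene-1,3-diox-4-en-4-olate (not isolated) | [Li]OC1=CC(=C)OC(C)(C)O1 | intermediate
17 | 2,2-dimethyl-6-[4-methyl-4-(triethylsilyloxy)pentyl]-4H-1,3-dioxin-4-one | CC1(C)OC(=O)C=C(CCCC(C)(C)O[Si](CC)(CC)CC)O1 | intermediate
18 | lithium 2,2-dimethyl-6-[4-methyl-4-(triethylsilyloxy)pentylidene]-1,3-diox-4-en-4-olate (not isolated) | [Li]OC1=CC(=CCCC(C)(C)O[Si](CC)(CC)CC)OC(C)(C)O1 | intermediate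
19 | 2,2-dimethyl-6-[4-methyl-4-(triethylsilyloxy)pentylidene]-4-(trimethylsilyloxy)-1,3-diox-4-ene, E/Z mixture | C[Si](C)(C)OC1=CC(=CCCC(C)(C)O[Si](CC)(CC)CC)OC(C)(C)O1 | intermediate
20 | (2S)-2-[7-(tert-butyldimethylsilyloxy)-2,2-dimethyl-2H-chromen-6-yl]-6-[1-(2,2-dimethyl-4-oxo-4H-1,3-dioxin-6-yl)-4-methyl-4-(triethylsilyloxy)pentyl]-4-(trimethylsilyloxy)-3,6-dihydro-2H-pyran, C8a and side-chain CH undefined (not isolated) | C[Si](C)(C)OC1=CC(C(CCC(C)(C)O[Si](CC)(CC)CC)C2=CC(=O)OC(C)(C)O2)O[C@H](c2cc3C=CC(C)(C)Oc3cc2O[Si](C)(C)C(C)(C)C)C1 | intermediate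
21 | (2S)-2-[7-(tert-butyldimethylsilyloxy)-2,2-dimethyl-2H-chromen-6-yl]-6-[1-(2,2-dimethyl-4-oxo-4H-1,3-dioxin-6-yl)-4-methyl-4-(triethylsilyloxy)pentyl]-2,3-dihydro-4H-pyran-4-one, both epimers at the side-chain CH | O=C1C=C(C(CCC(C)(C)O[Si](CC)(CC)CC)C2=CC(=O)OC(C)(C)O2)O[C@H](c2cc3C=CC(C)(C)Oc3cc2O[Si](C)(C)C(C)(C)C)C1 | intermediate
22 | acylketene from 21 by loss of acetone: (2S)-2-aryl-6-[1,3-dioxo-1-(ketenyl) chain] dihydropyranone (not isolated) | O=C=CC(=O)C(CCC(C)(C)O[Si](CC)(CC)CC)C1=CC(=O)C[C@@H](c2cc3C=CC(C)(C)Oc3cc2O[Si](C)(C)C(C)(C)C)O1 | intermediate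
23 | 4a-H cyclohexa-2,4-dienone tautomer of 24, C4a undefined (not isolated) | O=C1C[C@@H](c2cc3C=CC(C)(C)Oc3cc2O[Si](C)(C)C(C)(C)C)OC2=C(CCC(C)(C)O[Si](CC)(CC)CC)C(O)=CC(=O)C12 | intermediate
24 | (2S)-2-[7-(tert-butyldimethylsilyloxy)-2,2-dimethyl-2H-chromen-6-yl]-5,7-dihydroxy-8-[3-methyl-3-(triethylsilyloxy)butyl]-2,3-dihydro-4H-chromen-4-one | CC[Si](CC)(CC)OC(C)(C)CCc1c(O)cc(O)c2c1O[C@H](c1cc3C=CC(C)(C)Oc3cc1O[Si](C)(C)C(C)(C)C)CC2=O | intermediate
25 | (2S)-5,7-dihydroxy-8-(3-hydroxy-3-methylbutyl)-2-(7-hydroxy-2,2-dimethyl-2H-chromen-6-yl)-2,3-dihydro-4H-chromen-4-one | CC(C)(O)CCc1c(O)cc(O)c2c1O[C@H](c1cc3c(cc1O)OC(C)(C)C=C3)CC2=O | target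

**Step count and risks**

Total steps: 12. Longest linear sequence: 8 steps (steps 1, 2, 3, 4, 5, 10, 11, 12).

Steps most likely to fail:

1. Step 11 (proposed new method). The acylketene may be consumed by dimerisation or by traces of water (hydrolysis and decarboxylation), or closure at C4a may be too slow because the α-carbon of a vinylogous ester is a weak nucleophile, so that decomposition wins.
Fallback with known chemistry, setting out from iodide 14 and bromide 6 and returning at target 25: ring A is taken from a preformed chromone and C2 is set by rhodium-catalysed asymmetric conjugate arylation. Commercial 5,7-dihydroxy-4H-chromen-4-one is silylated (TBSOTf, 2,6-lutidine) to 5,7-bis(tert-butyldimethylsilyloxy)-4H-chromen-4-one F1. This is iodinated with N-iodosuccinimide at C8, the less hindered of the two activated positions, to 5,7-bis(tert-butyldimethylsilyloxy)-8-iodo-4H-chromen-4-one F2. Iodide 14 is converted with zinc dust and LiCl in THF into [3-methyl-3-(triethylsilyloxy)butyl]zinc iodide F3, and Negishi coupling with F2 (Pd(OAc)2, SPhos) gives 5,7-bis(tert-butyldimethylsilyloxy)-8-[3-methyl-3-(triethylsilyloxy)butyl]-4H-chromen-4-one F4. Bromide 6 is lithiated as in step 4 and aryllithium 7 is quenched with B(OiPr)3 to give [7-(tert-butyldimethylsilyloxy)-2,2-dimethyl-2H-chromen-6-yl]boronic acid F5. Asymmetric 1,4-addition of F5 to F4 ([RhCl(C2H4)2]2, a chiral diene ligand of the antipode that gives 2S, aqueous KOH, dioxane) should give the fully silylated flavanone (2S)-5,7-bis(tert-butyldimethylsilyloxy)-2-[7-(tert-butyldimethylsilyloxy)-2,2-dimethyl-2H-chromen-6-yl]-8-[3-methyl-3-(triethylsilyloxy)butyl]-2,3-dihydro-4H-chromen-4-one F6. HF·pyridine under the conditions of step 12 then gives 25.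

2. Step 10. The γ-branched dienol ether may add too slowly or through its α-carbon at the hindered oxocarbenium ion, leaving the enone to decompose under the Lewis acid.
Fallback, setting out from dienolate 16 (from dioxinone 15) and pyranone 11 and returning at 21: the unbranched nucleophile is used and the chain is attached last. Dienolate 16 is silylated with TMSCl to 2,2-dimethyl-6-methylidene-4-(trimethylsilyloxy)-1,3-diox-4-ene F7. Under TMSOTf catalysis this adds to 11 to give (2S)-2-[7-(tert-butyldimethylsilyloxy)-2,2-dimethyl-2H-chromen-6-yl]-6-[(2,2-dimethyl-4-oxo-4H-1,3-dioxin-6-yl)methyl]-4-(trimethylsilyloxy)-3,6-dihydro-2H-pyran F8. Pd(OAc)2 in MeCN then gives (2S)-2-[7-(tert-butyldimethylsilyloxy)-2,2-dimethyl-2H-chromen-6-yl]-6-[(2,2-dimethyl-4-oxo-4H-1,3-dioxin-6-yl)methyl]-2,3-dihydro-4H-pyran-4-one F9. Its doubly activated C8 methylene is alkylated with iodide 14 (Cs2CO3, DMF, rt) to give 21; the carbonate is too weak a base to deprotonate C3.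

3. Step 8. The dienolate may be too weak a nucleophile for an unactivated primary iodide, so that self-condensation of the dioxinone and α-alkylation take over.
Fallback, setting out from dienolate 16 and returning at 17: an allylic electrophile is used and the carbinol is made afterwards. Dienolate 16 is alkylated with 1-bromo-3-methylbut-2-ene to 2,2-dimethyl-6-(4-methylpent-3-en-1-yl)-4H-1,3-dioxin-4-one F10. Markovnikov hydration of the trisubstituted alkene (Co(acac)2, PhSiH3, O2, i-PrOH) gives 6-(4-hydroxy-4-methylpentyl)-2,2-dimethyl-4H-1,3-dioxin-4-one F11. Silylation with TESOTf and 2,6-lutidine gives 17.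

**Further compounds**

F1 | step 11 | 5,7-bis(tert-butyldimethylsilyloxy)-4H-chromen-4-one | O=c1ccoc2cc(O[Si](C)(C)C(C)(C)C)cc(O[Si](C)(C)C(C)(C)C)c12
F2 | step 11 | 5,7-bis(tert-butyldimethylsilyloxy)-8-iodo-4H-chromen-4-one | O=c1ccoc2c(I)c(O[Si](C)(C)C(C)(C)C)cc(O[Si](C)(C)C(C)(C)C)c12
F3 | step 11 | [3-methyl-3-(triethylsilyloxy)butyl]zinc iodide | CC[Si](CC)(CC)OC(C)(C)CC[Zn]I
F4 | step 11 | 5,7-bis(tert-butyldimethylsilyloxy)-8-[3-methyl-3-(triethylsilyloxy)butyl]-4H-chromen-4-one | O=c1ccoc2c(CCC(C)(C)O[Si](CC)(CC)CC)c(O[Si](C)(C)C(C)(C)C)cc(O[Si](C)(C)C(C)(C)C)c12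
F5 | step 11 | [7-(tert-butyldimethylsilyloxy)-2,2-dimethyl-2H-chromen-6-yl]boronic acid | OB(O)c1cc2C=CC(C)(C)Oc2cc1O[Si](C)(C)C(C)(C)C
F6 | step 11 | (2S)-5,7-bis(tert-butyldimethylsilyloxy)-2-[7-(tert-butyldimethylsilyloxy)-2,2-dimethyl-2H-chromen-6-yl]-8-[3-methyl-3-(triethylsilyloxy)butyl]-2,3-dihydro-4H-chromen-4-one | CC[Si](CC)(CC)OC(C)(C)CCc1c(O[Si](C)(C)C(C)(C)C)cc(O[Si](C)(C)C(C)(C)C)c2c1O[C@H](c1cc3C=CC(C)(C)Oc3cc1O[Si](C)(C)C(C)(C)C)CC2=O
F7 | step 10 | 2,2-dimethyl-6-methylidene-4-(trimethylsilyloxy)-1,3-diox-4-ene | C=C1C=C(O[Si](C)(C)C)OC(C)(C)O1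
F8 | step 10 | (2S)-2-[7-(tert-butyldimethylsilyloxy)-2,2-dimethyl-2H-chromen-6-yl]-6-[(2,2-dimethyl-4-oxo-4H-1,3-dioxin-6-yl)methyl]-4-(trimethylsilyloxy)-3,6-dihydro-2H-pyran | C[Si](C)(C)OC1=CC(CC2=CC(=O)OC(C)(C)O2)O[C@H](c2cc3C=CC(C)(C)Oc3cc2O[Si](C)(C)C(C)(C)C)C1
F9 | step 10 | (2S)-2-[7-(tert-butyldimethylsilyloxy)-2,2-dimethyl-2H-chromen-6-yl]-6-[(2,2-dimethyl-4-oxo-4H-1,3-dioxin-6-yl)methyl]-2,3-dihydro-4H-pyran-4-one | O=C1C=C(CC2=CC(=O)OC(C)(C)O2)O[C@H](c2cc3C=CC(C)(C)Oc3cc2O[Si](C)(C)C(C)(C)C)C1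
F10 | step 8 | 2,2-dimethyl-6-(4-methylpent-3-en-1-yl)-4H-1,3-dioxin-4-one | CC(C)=CCCC1=CC(=O)OC(C)(C)O1
F11 | step 8 | 6-(4-hydroxy-4-methylpentyl)-2,2-dimethyl-4H-1,3-dioxin-4-one | CC(C)(O)CCCC1=CC(=O)OC(C)(C)O1
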